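**Plan**

- Retrosynthetic cuts: the ester C–O bond between the cinnamoyl carbon and the danshensu oxygen; in the coumarin the C4–C4a, O1–C2 and C3–C4 bonds; and the O–CH2 ether bond that becomes the C3 aryloxy link.
- Enabling feature: the carbocyclic ring of the coumarin carries oxygen at C6, C7 and C8a, and C4a is ortho to O1 and para to the C7 oxygen. An acyl chain on O1 (C2–C3–C4) therefore holds an electrophilic C4 next to the most electron-rich free ring carbon.
- Forward: methyl ferulate is O-alkylated with tert-butyl bromoacetate (C2–C3), formylated and O-methylated (C4), the acid is freed and esterified with 3,4-dimethoxyphenol (O1–C2), and BF3·OEt2 closes the pyranone, the only ring made.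
- C4 is carried as a methyl enol ether, the acetal minus one methanol, so that the acid is unmasked from a tert-butyl ester by acid and hydroxide never has to distinguish two esters.
- End game: methyl ethers are exchanged for allyl ethers, the cinnamate is saponified and joined to tri-O-allyl danshensu, and Pd(PPh3)4 with morpholine removes all six allyl groups.
- Stereochemistry: the single (R) stereocentre is bought as sodium danshensu and is acylated on oxygen with retention; the E cinnamate comes from methyl ferulate.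

Key step: step 5

Remark: the enol ether bond of 5, 6 and 8 is drawn Z (methoxy cis to aryloxy), the isomer expected from O-methylation; its geometry does not matter, because C4 loses its methoxy group in step 5.

**Route**

Step 1
Reactants: 1 methyl ferulate; 2 tert-butyl bromoacetate
Product: 3 methyl (E)-3-[4-(2-tert-butoxy-2-oxoethoxy)-3-methoxyphenyl]prop-2-enoate
Conditions: K2CO3, acetone, reflux
Reagents that add atoms: none
Why: Williamson etherification, in which the phenoxide of 1 displaces bromide from the activated α-bromo ester by SN2 and the tert-butyl ester is chosen because acid can later remove it beside the methyl cinnamate.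

Step 2
Reactants: 3 methyl (E)-3-[4-(2-tert-butoxy-2-oxoethoxy)-3-methoxyphenyl]prop-2-enoate
Product: 5 tert-butyl (Z)-3-methoxy-2-{2-methoxy-4-[(E)-3-methoxy-3-oxoprop-1-en-1-yl]phenoxy}prop-2-enoate, via sodium formyl enolate 4 (not isolated)
Conditions: NaH, HCO2Me, THF, 0 °C to rt; then Me2SO4, DMF, 0 °C to rt
Reagents that add atoms: methyl formate COC=O; dimethyl sulfate COS(=O)(=O)OC
Why: Crossed Claisen formylation of the aryloxyacetate (the cinnamate has no enolisable hydrogen, its methyl ester exchanges degenerately with methoxide and the tert-butyl ester resists it) should give the stabilised enolate 4, whose O-methylation in DMF gives the β-methoxyacrylate as in the preparation of strobilurin-type enol ethers.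

Step 3
Reactants: 5 tert-butyl (Z)-3-methoxy-2-{2-methoxy-4-[(E)-3-methoxy-3-oxoprop-1-en-1-yl]phenoxy}prop-2-enoate
Product: 6 (Z)-3-methoxy-2-{2-methoxy-4-[(E)-3-methoxy-3-oxoprop-1-en-1-yl]phenoxy}prop-2-enoic acid
Conditions: TFA, CH2Cl2, 0 °C to rt; toluene azeotrope, no aqueous work-up
Reagents that add atoms: none
Why: Acidolysis of a tert-butyl ester by alkyl–oxygen cleavage, which under anhydrous conditions should leave the push–pull enol ether and the methyl ester untouched because neither can be hydrolysed without water.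

Step 4
Reactants: 6 (Z)-3-methoxy-2-{2-methoxy-4-[(E)-3-methoxy-3-oxoprop-1-en-1-yl]phenoxy}prop-2-enoic acid; 7 3,4-dimethoxyphenol
Product: 8 3,4-dimethoxyphenyl (Z)-3-methoxy-2-{2-methoxy-4-[(E)-3-methoxy-3-oxoprop-1-en-1-yl]phenoxy}prop-2-enoate
Conditions: DCC, DMAP (cat.), CH2Cl2, 0 °C to rt
Reagents that add atoms: none
Why: Steglich esterification, in which DMAP passes the acyl group from the O-acylisourea to the electron-rich phenol under neutral conditions that the enol ether tolerates.

Step 5
Reactants: 8 3,4-dimethoxyphenyl (Z)-3-methoxy-2-{2-methoxy-4-[(E)-3-methoxy-3-oxoprop-1-en-1-yl]phenoxy}prop-2-enoate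
Product: 10 methyl (E)-3-{4-[(6,7-dimethoxy-2-oxo-2H-chromen-3-yl)oxy]-3-methoxyphenyl}prop-2-enoate, via 4-methoxy-3,4-dihydrocoumarin 9 (not isolated)
Conditions: BF3·OEt2 (3 equiv), CH2Cl2 (0.02 M), 0 °C to rt
Reagents that add atoms: none
Why: BF3 binds the ester carbonyl of the β-methoxyacrylate, so that the methoxy-bearing carbon (the future C4) becomes a vinylogous oxocarbenium centre, the same electrophile that ionisation of the corresponding dimethyl acetal would deliver. The carbon of the dimethoxyphenyl ester ring that is ortho to the ester oxygen and para to a methoxy group (the future C4a) attacks it in an intramolecular Friedel–Crafts alkylation, giving the 4-methoxy-3,4-dihydrocoumarin 9, from which ionisation of the benzylic methoxy group (assisted by the para C7 methoxy) and loss of the C3 proton expel methanol and leave the aromatic pyranone. The closest known reaction type is the von Pechmann coumarin synthesis with formylacetic ester equivalents, here in the intramolecular form also known from the acid cyclisation of 3-alkoxyacrylanilides to 2-quinolones. The pyranone closes in a six-membered mode, 6-exo-trig with respect to the C4=O+ bond of the oxocarbenium form, and because the O1–C2 ester is already in place only the C4–C4a bond has to form. No stereocentre remains, since C3 and C4 of 9 both end as sp2 carbons. The step needs attack at the ring carbon para to methoxy and not at the crowded carbon between the two oxygens, which the para-directing methoxy group and the steric difference secure, and it needs to outrun five-membered closure onto the aryloxy ring, whose only free ortho carbon gains nothing from the meta methoxy group and whose ether oxygen is conjugated to the para propenoate.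

Step 6
Reactants: 10 methyl (E)-3-{4-[(6,7-dimethoxy-2-oxo-2H-chromen-3-yl)oxy]-3-methoxyphenyl}prop-2-enoate
Product: 11 methyl (E)-3-{4-[(6,7-dihydroxy-2-oxo-2H-chromen-3-yl)oxy]-3-hydroxyphenyl}prop-2-enoate
Conditions: BBr3, CH2Cl2, −78 °C to 0 °C; then H2O
Reagents that add atoms: none
Why: Boron tribromide cleavage of aryl methyl ethers by bromide attack on the methyl group of the boron-complexed ether, which cannot touch the C3–O–aryl link (no sp3 carbon) and is slow on the lactone and the methyl ester at low temperature.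

Step 7
Reactants: 11 methyl (E)-3-{4-[(6,7-dihydroxy-2-oxo-2H-chromen-3-yl)oxy]-3-hydroxyphenyl}prop-2-enoate
Product: 12 methyl (E)-3-{3-(allyloxy)-4-{[6,7-bis(allyloxy)-2-oxo-2H-chromen-3-yl]oxy}phenyl}prop-2-enoate
Conditions: allyl bromide, K2CO3, DMF, rt, argon
Reagents that add atoms: allyl bromide C=CCBr
Why: Williamson etherification of the three phenols, installing groups that zerovalent palladium can later remove without hydrogenation, strong acid or strong base.

Step 8
Reactants: 12 methyl (E)-3-{3-(allyloxy)-4-{[6,7-bis(allyloxy)-2-oxo-2H-chromen-3-yl]oxy}phenyl}prop-2-enoate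
Product: 14 (E)-3-{3-(allyloxy)-4-{[6,7-bis(allyloxy)-2-oxo-2H-chromen-3-yl]oxy}phenyl}prop-2-enoic acid, via ring-opened trilithium coumarinate 13 (not isolated)
Conditions: LiOH, THF–H2O, rt; then 1 M HCl to pH 2
Reagents that add atoms: lithium hydroxide [Li+].[OH-]
Why: Saponification of the methyl ester, in which hydroxide also opens the lactone to the cis-coumarinate 13 that should relactonise at once on acidification because phenol and carboxyl are held cis on the C3=C4 bond, while the allyl ethers are inert to base.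

Step 9
Reactants: 15 sodium (R)-3-(3,4-dihydroxyphenyl)-2-hydroxypropanoate (sodium danshensu)
Product: 16 allyl (R)-3-[3,4-bis(allyloxy)phenyl]-2-hydroxypropanoate
Conditions: allyl bromide, K2CO3, DMF, rt, argon
Reagents that add atoms: allyl bromide C=CCBr
Why: O-Alkylation of the carboxylate and the two phenoxides, whereas the secondary alcohol is not deprotonated by carbonate and no bond to the stereocentre is broken, so the R configuration is kept.

Step 10
Reactants: 14 (E)-3-{3-(allyloxy)-4-{[6,7-bis(allyloxy)-2-oxo-2H-chromen-3-yl]oxy}phenyl}prop-2-enoic acid; 16 allyl (R)-3-[3,4-bis(allyloxy)phenyl]-2-hydroxypropanoate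
Product: 17 allyl (R)-3-[3,4-bis(allyloxy)phenyl]-2-{[(E)-3-{3-(allyloxy)-4-{[6,7-bis(allyloxy)-2-oxo-2H-chromen-3-yl]oxy}phenyl}prop-2-enoyl]oxy}propanoate
Conditions: DCC, DMAP (cat.), CH2Cl2, 0 °C to rt
Reagents that add atoms: none
Why: Steglich esterification, which forms the acyl–oxygen bond and leaves the C–O bond of the stereocentre intact, so the R configuration of 16 passes into 17 with retention.

Step 11
Reactants: 17 allyl (R)-3-[3,4-bis(allyloxy)phenyl]-2-{[(E)-3-{3-(allyloxy)-4-{[6,7-bis(allyloxy)-2-oxo-2H-chromen-3-yl]oxy}phenyl}prop-2-enoyl]oxy}propanoate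
Product: 18 (R)-3-(3,4-dihydroxyphenyl)-2-{[(E)-3-{4-[(6,7-dihydroxy-2-oxo-2H-chromen-3-yl)oxy]-3-hydroxyphenyl}prop-2-enoyl]oxy}propanoic acid
Conditions: Pd(PPh3)4 (cat.), morpholine, THF, rt, argon; dilute HCl work-up
Reagents that add atoms: none
Why: Tsuji–Trost deallylation, in which zerovalent palladium ionises the five allyl aryl ethers and the allyl ester to π-allyl complexes that morpholine captures, under near-neutral conditions that should spare the cinnamate ester, the lactone, both alkenes and the stereocentre.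

**Compound list**

1 | methyl ferulate | COC(=O)/C=C/c1ccc(O)c(OC)c1 | starting material
2 | tert-butyl bromoacetate | CC(C)(C)OC(=O)CBr | starting material
3 | methyl (E)-3-[4-(2-tert-butoxy-2-oxoethoxy)-3-methoxyphenyl]prop-2-enoate | COC(=O)/C=C/c1ccc(OCC(=O)OC(C)(C)C)c(OC)c1 | intermediate
4 | sodium enolate of tert-butyl 2-{2-methoxy-4-[(E)-3-methoxy-3-oxoprop-1-en-1-yl]phenoxy}-3-oxopropanoate (formed in the flask; enolate geometry not fixed) | [Na+].[O-]C=C(Oc1ccc(/C=C/C(=O)OC)cc1OC)C(=O)OC(C)(C)C | intermediate
5 | tert-butyl (Z)-3-methoxy-2-{2-methoxy-4-[(E)-3-methoxy-3-oxoprop-1-en-1-yl]phenoxy}prop-2-enoate | CO/C=C(\Oc1ccc(/C=C/C(=O)OC)cc1OC)C(=O)OC(C)(C)C | intermediate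
6 | (Z)-3-methoxy-2-{2-methoxy-4-[(E)-3-methoxy-3-oxoprop-1-en-1-yl]phenoxy}prop-2-enoic acid | CO/C=C(\Oc1ccc(/C=C/C(=O)OC)cc1OC)C(=O)O | intermediate
7 | 3,4-dimethoxyphenol | COc1ccc(O)cc1OC | starting material
8 | 3,4-dimethoxyphenyl (Z)-3-methoxy-2-{2-methoxy-4-[(E)-3-methoxy-3-oxoprop-1-en-1-yl]phenoxy}prop-2-enoate | CO/C=C(\Oc1ccc(/C=C/C(=O)OC)cc1OC)C(=O)Oc1ccc(OC)c(OC)c1 | intermediate
9 | methyl (E)-3-{3-methoxy-4-[(4,6,7-trimethoxy-2-oxo-3,4-dihydro-2H-chromen-3-yl)oxy]phenyl}prop-2-enoate (formed in the flask; racemic mixture of diastereomers) | COC(=O)/C=C/c1ccc(OC2C(OC)c3cc(OC)c(OC)cc3OC2=O)c(OC)c1 | intermediate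
10 | methyl (E)-3-{4-[(6,7-dimethoxy-2-oxo-2H-chromen-3-yl)oxy]-3-methoxyphenyl}prop-2-enoate | COC(=O)/C=C/c1ccc(Oc2cc3cc(OC)c(OC)cc3oc2=O)c(OC)c1 | intermediate
11 | methyl (E)-3-{4-[(6,7-dihydroxy-2-oxo-2H-chromen-3-yl)oxy]-3-hydroxyphenyl}prop-2-enoate | COC(=O)/C=C/c1ccc(Oc2cc3cc(O)c(O)cc3oc2=O)c(O)c1 | intermediate
12 | methyl (E)-3-{3-(allyloxy)-4-{[6,7-bis(allyloxy)-2-oxo-2H-chromen-3-yl]oxy}phenyl}prop-2-enoate | COC(=O)/C=C/c1ccc(Oc2cc3cc(OCC=C)c(OCC=C)cc3oc2=O)c(OCC=C)c1 | intermediate
13 | trilithium (E)-2-{2-(allyloxy)-4-[(E)-2-carboxylatoethenyl]phenoxy}-3-[4,5-bis(allyloxy)-2-oxidophenyl]prop-2-enoate (formed in the flask; lactone opened, carboxylate cis to the aryl group) | [Li+].[Li+].[Li+].[O-]C(=O)/C=C/c1ccc(O/C(=C/c2cc(OCC=C)c(OCC=C)cc2[O-])C([O-])=O)c(OCC=C)c1 | intermediate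
14 | (E)-3-{3-(allyloxy)-4-{[6,7-bis(allyloxy)-2-oxo-2H-chromen-3-yl]oxy}phenyl}prop-2-enoic acid | OC(=O)/C=C/c1ccc(Oc2cc3cc(OCC=C)c(OCC=C)cc3oc2=O)c(OCC=C)c1 | intermediate
15 | sodium (R)-3-(3,4-dihydroxyphenyl)-2-hydroxypropanoate (sodium danshensu) | [Na+].O[C@H](Cc1ccc(O)c(O)c1)C([O-])=O | starting material
16 | allyl (R)-3-[3,4-bis(allyloxy)phenyl]-2-hydroxypropanoate | O[C@H](Cc1ccc(OCC=C)c(OCC=C)c1)C(=O)OCC=C | intermediate
17 | allyl (R)-3-[3,4-bis(allyloxy)phenyl]-2-{[(E)-3-{3-(allyloxy)-4-{[6,7-bis(allyloxy)-2-oxo-2H-chromen-3-yl]oxy}phenyl}prop-2-enoyl]oxy}propanoate | O=C(/C=C/c1ccc(Oc2cc3cc(OCC=C)c(OCC=C)cc3oc2=O)c(OCC=C)c1)O[C@H](Cc1ccc(OCC=C)c(OCC=C)c1)C(=O)OCC=C | intermediate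
18 | (R)-3-(3,4-dihydroxyphenyl)-2-{[(E)-3-{4-[(6,7-dihydroxy-2-oxo-2H-chromen-3-yl)oxy]-3-hydroxyphenyl}prop-2-enoyl]oxy}propanoic acid (CNP0318082.1) | O=C(/C=C/c1ccc(Oc2cc3cc(O)c(O)cc3oc2=O)c(O)c1)O[C@H](Cc1ccc(O)c(O)c1)C(=O)O | target

**Step count and risks**

Total step count: 11. Longest linear sequence: 10 steps (steps 1 to 8, then 10 and 11, from methyl ferulate); step 9 is a one-step side branch.

Steps most likely to fail:

1. Step 5. The cationic C4 may be captured by the aryloxy ring in a five-membered closure, or the activated aryl ester may be cleaved or suffer acyl migration before the C–C bond forms. The fallback forms the C3–C4 bond last instead, by a Perkin–Oglialoro condensation. It sets out from 3: TFA in CH2Cl2 removes the tert-butyl group to give {2-methoxy-4-[(E)-3-methoxy-3-oxoprop-1-en-1-yl]phenoxy}acetic acid F1. Heating F1 with commercial 2-hydroxy-4,5-dimethoxybenzaldehyde in Ac2O and Et3N at 110 °C acylates the phenol and closes the ring by intramolecular aldol condensation. The fallback comes back to the route at 10.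

2. Step 2. The ester enolate or methoxide may add in Michael fashion to the cinnamate of a second molecule in competition with formylation, and methylation may go partly to carbon. The fallback introduces C4 without a stoichiometric strong base. It sets out from 3: tert-butoxybis(dimethylamino)methane in toluene at 80 °C should give tert-butyl (Z)-3-(dimethylamino)-2-{2-methoxy-4-[(E)-3-methoxy-3-oxoprop-1-en-1-yl]phenoxy}prop-2-enoate F2. Dilute aqueous HCl in THF at rt hydrolyses the enamine to tert-butyl (E)-3-hydroxy-2-{2-methoxy-4-[(E)-3-methoxy-3-oxoprop-1-en-1-yl]phenoxy}prop-2-enoate F3, the enol of the formyl ester. Me2SO4 and K2CO3 in acetone then methylate the enol oxygen, and the fallback comes back to the route at 5.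

3. Step 10. Acylation of the hindered secondary alcohol next to an ester may be slow enough for the O-acylisourea to rearrange to an unreactive N-acylurea. The fallback replaces in situ carbodiimide activation by a preformed acyl chloride. It sets out from 14: oxalyl chloride with catalytic DMF in CH2Cl2 at 0 °C gives (E)-3-{3-(allyloxy)-4-{[6,7-bis(allyloxy)-2-oxo-2H-chromen-3-yl]oxy}phenyl}prop-2-enoyl chloride F4. Treating F4 with 16 and pyridine in CH2Cl2 at 0 °C forms the ester with retention, and the fallback comes back to the route at 17.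

**Further compounds**

F1 | step 5 | {2-methoxy-4-[(E)-3-methoxy-3-oxoprop-1-en-1-yl]phenoxy}acetic acid | COC(=O)/C=C/c1ccc(OCC(=O)O)c(OC)c1
F2 | step 2 | tert-butyl (Z)-3-(dimethylamino)-2-{2-methoxy-4-[(E)-3-methoxy-3-oxoprop-1-en-1-yl]phenoxy}prop-2-enoate | CN(C)/C=C(\Oc1ccc(/C=C/C(=O)OC)cc1OC)C(=O)OC(C)(C)C
F3 | step 2 | tert-butyl (E)-3-hydroxy-2-{2-methoxy-4-[(E)-3-methoxy-3-oxoprop-1-en-1-yl]phenoxy}prop-2-enoate | O/C=C(/Oc1ccc(/C=C/C(=O)OC)cc1OC)C(=O)OC(C)(C)C
F4 | step 10 | (E)-3-{3-(allyloxy)-4-{[6,7-bis(allyloxy)-2-oxo-2H-chromen-3-yl]oxy}phenyl}prop-2-enoyl chloride | ClC(=O)/C=C/c1ccc(Oc2cc3cc(OCC=C)c(OCC=C)cc3oc2=O)c(OCC=C)c1
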